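The cyclopentane is disconnected to a cyclohexanone: its ring-fusion CH (C-3a) carries the future exo-methylene carbon C-4 between the quaternary methyl carbon C-7a and the side-chain carbon C-3, exactly the pattern left when a ring carbonyl carbon is extruded onto its neighbour. (R)-Carvone supplies this six-membered ring, the C-3 stereocentre and the branched side chain. Photochemical Wolff rearrangement of the derived 2,2,5-trisubstituted 6-diazocyclohexanone contracts the ring, and the ketene carbon (C-4) is trapped by the side-chain hydroxyl as a cis-fused δ-lactone, fixing the all-cis cyclopentane in one operation. The cyclohexane is then annulated by anionic acylation of that lactone and the eleven-membered ring closed by Nozaki–Hiyama–Kishi coupling before hydroxyl-directed epoxidation.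

Key step: step 6

Remark: cyclohexanones 4–8 carry cyclohexanone locants (C-1 carbonyl, C-2 quaternary carbon, C-5 side-chain carbon, C-6 diazo carbon), lactones 10–12 cyclopenta[c]pyran locants, and hydrindanes 14–26 octahydroindene locants (C-7a quaternary methyl carbon, C-3a ring-fusion CH, C-3 side-chain carbon, C-4 carbonyl or methylidene carbon, C-5 arm-bearing carbon, C-7 oxygen-bearing carbon). The antipodes of the chiral controller and acid in steps 7 and 14 are assigned from the usual facial models for simple substrates; each has an available enantiomer, and both antipodes of the ligand in step 4 are also available.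

Step 1
Reactants: 1 (R)-(−)-carvone
Product: 3 trimethyl{[(5R)-2-methyl-5-(prop-1-en-2-yl)cyclohex-1-en-1-yl]oxy}silane, via lithium enolate 2 (not isolated)
Conditions: LiBH(s-Bu)3, THF, −78 °C; then Me3SiCl, Et3N, −78 °C to rt
Reagents that add atoms: chlorotrimethylsilane, C[Si](C)(C)Cl
Why: Conjugate hydride addition of the bulky borohydride to the β-unsubstituted enone gives the tetrasubstituted lithium enolate regiospecifically and O-silylation traps it (1,4-reduction/enolate trapping); the carvone stereocentre is not involved.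

Step 2
Reactants: 3 silyl enol ether
Product: 4 (2R,5R)-2-(dimethoxymethyl)-2-methyl-5-(prop-1-en-2-yl)cyclohexan-1-one (acetal carbon cis to the isopropenyl group)
Conditions: HC(OMe)3, Me3SiOTf (10 mol %), CH2Cl2, −78 °C
Reagents that add atoms: trimethyl orthoformate, COC(OC)OC
Why: Mukaiyama-type addition of the silyl enol ether to the dimethoxycarbenium ion released from the orthoformate creates the quaternary centre; the electrophile enters axially on the half-chair that keeps the isopropenyl group equatorial, i.e. cis to it, the sense seen in alkylations of carvone-derived enolates.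

Step 3
Reactants: 4 keto acetal
Product: 5 (2R,5R)-2-(dimethoxymethyl)-5-(3-hydroxyprop-1-en-2-yl)-2-methylcyclohexan-1-one
Conditions: SeO2 (cat.), t-BuOOH, CH2Cl2, rt
Reagents that add atoms: tert-butyl hydroperoxide, CC(C)(C)OO
Why: Allylic hydroxylation by SeO2 (ene reaction then [2,3]-sigmatropic shift) takes the methyl group of the 1,1-disubstituted alkene in preference to the ring methine, and t-BuOOH re-oxidises selenium so that the product stays at the alcohol level.

Step 4
Reactants: 5 allylic alcohol
Product: 6 (2R,5R)-2-(dimethoxymethyl)-5-[(2S)-1-hydroxypropan-2-yl]-2-methylcyclohexan-1-one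
Conditions: Ru(OAc)2(BINAP) (1 mol %, the antipode that gives the (2S) side chain of 6), H2 (50 atm), MeOH, rt
Reagents that add atoms: none
Why: Hydroxyl-directed asymmetric hydrogenation of the allylic alcohol with a Ru–BINAP catalyst sets the methyl-bearing stereocentre under ligand control (no ring substituent flanks the side chain to oppose it), the choice of ligand enantiomer being settled by one calibration run; the hindered ketone and the acetal are inert.

Step 5
Reactants: 6 hydroxy ketone
Product: 8 (2R,5S)-6-diazo-2-(dimethoxymethyl)-5-[(2S)-1-hydroxypropan-2-yl]-2-methylcyclohexan-1-one, via bis(trifluoroacetyl) derivative 7 (not isolated)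
Conditions: LiN(SiMe3)2 (2.2 equiv), THF, −78 °C; CF3CO2CH2CF3; aq. HCl work-up, crude 7 taken on; then MsN3, Et3N, H2O, MeCN, rt
Reagents that add atoms: methanesulfonyl azide, CS(=O)(=O)N=[N+]=[N-]
Why: Detrifluoroacetylative (Regitz-type) diazo transfer: C-6, the only enolisable position, is activated as the trifluoroacetyl ketone and exchanges with mesyl azide, while the trifluoroacetate formed on the primary hydroxyl is hydrolysed in the aqueous triethylamine medium.

Step 6
Reactants: 8 diazo ketone
Product: 11 cis-fused 4,7-dimethyl-1-oxooctahydrocyclopenta[c]pyran-7-carbaldehyde (4-CH3/4a-H/7a-H/7-CH3 on one face), via ketene 9 (not isolated), via lactone acetal 10 (not isolated)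
Conditions: hν (350 nm, Pyrex), MeCN, rt; then 1 M HCl, rt
Reagents that add atoms: water, O
Why: Light expels N2 from the cyclic α-diazo ketone, whose locked s-cis geometry lets the C-1–C-2 bond migrate to C-6 in concert (photochemical Wolff rearrangement, the classical ring contraction of 2-diazocyclohexanones); the six-membered ring becomes the cyclopentane and the former carbonyl carbon leaves the ring as a ketene carbon. The migrating quaternary carbon C-2 keeps its configuration and the C-5 stereocentre is untouched. The side-chain hydroxyl then adds to the ketene carbonyl carbon (6-exo-dig lactonisation), closing the δ-lactone ring. The new ring-fusion stereocentre is set when the enol lactone tautomerises: the cis-fused bicycle is the one reached comfortably, and protonation anti to the dimethoxymethyl group places H cis to the quaternary methyl group. The step needs migration to outrun O–H or C–H insertion of a free carbene, which the concerted pathway of the s-cis diazo ketone and the absence of any external nucleophile secure. Aqueous acid in the same flask finally hydrolyses the dimethyl acetal to the aldehyde.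

Step 7
Reactants: 11 lactone aldehyde
Product: 12 cis-fused 7-[(1S)-3-bromo-1-hydroxybut-3-en-1-yl]-4,7-dimethylhexahydrocyclopenta[c]pyran-1(3H)-one
Conditions: (S,S)-2-bromo-4,5-diphenyl-1,3-bis(p-tolylsulfonyl)-1,3,2-diazaborolidine, tributyl(2-bromoallyl)stannane, CH2Cl2, rt; then 11, −78 °C; aq. work-up
Reagents that add atoms: tributyl(2-bromoallyl)stannane, C=C(Br)C[Sn](CCCC)(CCCC)CCCC
Why: Reagent-controlled 2-bromoallylboration through a chair transition state on the chiral diazaborolidine adds the allyl unit to the neopentyl aldehyde; the (S,S)-controller is chosen as the matched partner of the Felkin–Anh preference (attack anti to the ring-fusion carbon C-7a), which gives the (S)-carbinol needed for the later 7-acyloxy group.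

Step 8
Reactants: 12 bromoallyl carbinol
Product: 14 7-hydroxy-3-[(2S)-1-hydroxypropan-2-yl]-7a-methyl-5-methylideneoctahydro-4H-inden-4-one (3-H/3a-H/7a-CH3/7-OH on one face), via dilithio alkoxide 13 (not isolated)
Conditions: t-BuLi (3.2 equiv), THF, −78 to −20 °C; aq. NH4Cl
Reagents that add atoms: none
Why: Bromine–lithium exchange gives a vinyllithium that attacks the lactone carbonyl in a 6-exo-trig sense (Parham-type anionic cyclisation, intramolecular acylation); the lithium hemiketalate resists a second addition and collapses on work-up to the α-methylene ketone and the primary alcohol, with no stereocentre formed or touched.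

Step 9
Reactants: 14 dihydroxy enone
Product: 15 5-(1,3-dioxolan-2-ylmethyl)-7-hydroxy-3-[(2S)-1-hydroxypropan-2-yl]-7a-methyloctahydro-4H-inden-4-one (C-5 arm cis to 7-OH and 7a-CH3)
Conditions: 1,3-dioxolane (solvent), (n-Bu4N)4[W10O32] (2 mol %), hν (365 nm), rt
Reagents that add atoms: 1,3-dioxolane, C1COCO1
Why: Decatungstate-photocatalysed hydrogen abstraction from C-2 of 1,3-dioxolane and Giese addition of the nucleophilic dioxolanyl radical to the exocyclic enone install the masked acetaldehyde arm; hydrogen return to the planar α-keto radical at C-5 occurs axially on the chair that keeps the C-3a–C-3 bond axial, giving the equatorial arm, which is also the more stable epimer.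

Step 10
Reactants: 15 keto diol
Product: 16 (2S)-2-[5-(1,3-dioxolan-2-ylmethyl)-7-hydroxy-7a-methyl-4-oxooctahydro-1H-inden-3-yl]propanal
Conditions: TEMPO (10 mol %), PhI(OAc)2, CH2Cl2, rt
Reagents that add atoms: none
Why: Oxoammonium (TEMPO) oxidation with PhI(OAc)2 as terminal oxidant is selective for the primary alcohol over the hindered secondary one and stops at the aldehyde without touching its α-stereocentre.

Step 11
Reactants: 16 hydroxy aldehyde
Product: 17 7-O-propionate of 16
Conditions: (EtCO)2O, DMAP (cat.), pyridine, CH2Cl2, 0 °C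
Reagents that add atoms: propionic anhydride, CCC(=O)OC(=O)CC
Why: DMAP-catalysed acylation of the only free hydroxyl gives the propionate, a weak base and low temperature sparing the α-stereocentre of the aldehyde.

Step 12
Reactants: 18 but-2-yn-1-ol
Product: 19 but-2-yn-1-yl methyl carbonate
Conditions: ClCO2Me, pyridine, CH2Cl2, 0 °C
Reagents that add atoms: methyl chloroformate, COC(=O)Cl
Why: Acylation of the primary propargylic alcohol by the chloroformate provides the carbonate leaving group for the next step.

Step 13
Reactants: 19 propargylic carbonate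
Product: 20 2-(buta-2,3-dien-2-yl)-4,4,5,5-tetramethyl-1,3,2-dioxaborolane
Conditions: B2pin2, CuO-t-Bu (10 mol %), Xantphos (10 mol %), THF, 50 °C
Reagents that add atoms: bis(pinacolato)diboron, CC1(C)OB(OC1(C)C)B1OC(C)(C)C(C)(C)O1
Why: Copper-catalysed SN2′ borylation of the propargylic carbonate: the boryl–copper species adds to the alkyne carbon remote from the leaving group and anti-elimination with loss of CO2 and methoxide gives the 1-methylallenylboronate.

Step 14
Reactants: 17 aldehyde propionate; 20 allenylboronate
Product: 21 5-(1,3-dioxolan-2-ylmethyl)-3-[(2S,3S)-3-hydroxyhept-5-yn-2-yl]-7a-methyl-4-oxooctahydro-1H-inden-7-yl propanoate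
Conditions: (S)-TRIP (10 mol %), 4 Å MS, toluene, −20 °C; aq. work-up
Reagents that add atoms: 2-(buta-2,3-dien-2-yl)-4,4,5,5-tetramethyl-1,3,2-dioxaborolane (20), C=C=C(C)B1OC(C)(C)C(C)(C)O1
Why: Allenylboration of the aldehyde through a six-membered chair transition state (SE2′) gives the but-2-ynyl carbinol; the chiral phosphoric acid activates the boronate and selects the aldehyde face that the Felkin–Anh model also prefers (attack anti to the ring carbon), so methyl and hydroxyl end up syn, and the hindered ketone does not compete.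

Step 15
Reactants: 21 homopropargylic alcohol
Product: 22 acetate of 21 (side chain (2S,3S)-3-acetoxyhept-5-yn-2-yl)
Conditions: Ac2O, DMAP, pyridine, CH2Cl2, rt
Reagents that add atoms: acetic anhydride, CC(=O)OC(C)=O
Why: DMAP-catalysed acetylation of the single free hydroxyl.

Step 16
Reactants: 22 keto diester
Product: 23 4-methylidene analogue of 22
Conditions: Zn, CH2Br2, TiCl4, THF–CH2Cl2, 0 °C to rt
Reagents that add atoms: dibromomethane, BrCBr
Why: Takai–Lombardo methylenation with the zinc–dibromomethane–TiCl4 reagent converts the hindered, enolisable ketone into the exocyclic alkene under non-basic conditions, so C-5 and C-3a do not epimerise and esters and acetal survive.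

Step 17
Reactants: 23 alkyne
Product: 25 3-[(2S,3S,5E)-3-acetoxy-6-iodohept-5-en-2-yl]-5-(1,3-dioxolan-2-ylmethyl)-7a-methyl-4-methylideneoctahydro-1H-inden-7-yl propanoate, via alkenylzirconocene chloride 24 (not isolated)
Conditions: Cp2Zr(H)Cl (2.5 equiv), THF, rt; then I2, 0 °C
Reagents that add atoms: iodine, II
Why: Syn-hydrozirconation of the 2-alkyne puts zirconium on the methyl-bearing carbon (steric control, sharpened by equilibration with excess reagent) and iodinolysis with retention gives the (E)-2-iodoalkene; the alkyne reacts faster than the hindered 1,1-disubstituted alkene or the esters.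

Step 18
Reactants: 25 dioxolane
Product: 26 5-(2-oxoethyl) analogue of 25 (aldehyde)
Conditions: PPTS (cat.), acetone–H2O, 50 °C
Reagents that add atoms: water, O
Why: Mild acid-catalysed hydrolysis of the dioxolane frees the aldehyde without harming esters, vinyl iodide or the exocyclic alkene.

Step 19
Reactants: 26 iodo aldehyde
Product: 27 tricyclic (E)-allylic alcohol: eleven-membered ring closed between the iodine-bearing alkene carbon and the aldehyde carbon of 26, (R)-carbinol
Conditions: CrCl2 (8 equiv), NiCl2 (1 mol %), DMSO–THF, rt, 2 mM; aq. work-up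
Reagents that add atoms: none
Why: Nozaki–Hiyama–Kishi coupling: oxidative addition of the vinyl iodide to zerovalent nickel, transmetalation to trivalent chromium and aldehyde-selective addition of the alkenylchromium close the eleven-membered ring (exo-trig on the aldehyde) under high dilution with retention of the E geometry; the carbinol centre is set by the macrocyclic transition state, the (R)-epimer being the one required.

Step 20
Reactants: 27 macrocyclic allylic alcohol
Product: 28 CNP0415604.1 (target)
Conditions: m-CPBA (1.05 equiv), NaHCO3, CH2Cl2, 0 °C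
Reagents that add atoms: 3-chloroperoxybenzoic acid, OOC(=O)c1cccc(Cl)c1
Why: Peracid epoxidation of the more nucleophilic trisubstituted alkene (Prilezhaev reaction with Henbest direction): oxygen is delivered syn to the allylic hydroxyl through the hydrogen-bonded transition state on the outer face of the E-cycloundecene, which gives the threo epoxy alcohol of the target, while the hindered exocyclic alkene reacts more slowly.

Compound list
1 | (R)-(−)-carvone, (5R)-2-methyl-5-(prop-1-en-2-yl)cyclohex-2-en-1-one | CC1=CC[C@H](CC1=O)C(C)=C | starting material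
2 | lithium (5R)-2-methyl-5-(prop-1-en-2-yl)cyclohex-1-en-1-olate | [Li]OC1=C(C)CC[C@@H](C(C)=C)C1 | intermediate (not isolated)
3 | trimethyl{[(5R)-2-methyl-5-(prop-1-en-2-yl)cyclohex-1-en-1-yl]oxy}silane | C[Si](C)(C)OC1=C(C)CC[C@@H](C(C)=C)C1 | intermediate
4 | (2R,5R)-2-(dimethoxymethyl)-2-methyl-5-(prop-1-en-2-yl)cyclohexan-1-one | COC(OC)[C@@]1(C)CC[C@@H](C(C)=C)CC1=O | intermediate
5 | (2R,5R)-2-(dimethoxymethyl)-5-(3-hydroxyprop-1-en-2-yl)-2-methylcyclohexan-1-one | COC(OC)[C@@]1(C)CC[C@@H](C(=C)CO)CC1=O | intermediate
6 | (2R,5R)-2-(dimethoxymethyl)-5-[(2S)-1-hydroxypropan-2-yl]-2-methylcyclohexan-1-one | COC(OC)[C@@]1(C)CC[C@@H]([C@H](C)CO)CC1=O | intermediate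
7 | 6-trifluoroacetyl derivative of 6 with the primary hydroxyl as trifluoroacetate | COC(OC)[C@@]1(C)CC[C@@H]([C@H](C)COC(=O)C(F)(F)F)C(C(=O)C(F)(F)F)C1=O | intermediate (not isolated)
8 | (2R,5S)-6-diazo-2-(dimethoxymethyl)-5-[(2S)-1-hydroxypropan-2-yl]-2-methylcyclohexan-1-one | COC(OC)[C@@]1(C)CC[C@@H]([C@H](C)CO)C(=[N+]=[N-])C1=O | intermediate
9 | ketene: {2-(dimethoxymethyl)-5-[(2S)-1-hydroxypropan-2-yl]-2-methylcyclopentylidene}methanone | COC(OC)[C@@]1(C)CC[C@@H]([C@H](C)CO)C1=C=O | intermediate (not isolated)
10 | cis-fused 7-(dimethoxymethyl)-4,7-dimethylhexahydrocyclopenta[c]pyran-1(3H)-one, 4-CH3/4a-H/7a-H/7-CH3 on one face | COC(OC)[C@@]1(C)CC[C@@H]([C@H](C)COC2=O)[C@H]12 | intermediate (not isolated)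
11 | cis-fused 4,7-dimethyl-1-oxooctahydrocyclopenta[c]pyran-7-carbaldehyde, same face relationships as 10 | O=C[C@@]1(C)CC[C@@H]([C@H](C)COC2=O)[C@H]12 | intermediate
12 | cis-fused 7-[(1S)-3-bromo-1-hydroxybut-3-en-1-yl]-4,7-dimethylhexahydrocyclopenta[c]pyran-1(3H)-one | C=C(Br)C[C@H](O)[C@@]1(C)CC[C@@H]([C@H](C)COC2=O)[C@H]12 | intermediate
13 | dilithio species of 12 (lithium alkoxide, 2-lithioallyl) | [Li]C(=C)C[C@H](O[Li])[C@@]1(C)CC[C@@H]([C@H](C)COC2=O)[C@H]12 | intermediate (not isolated)
14 | 7-hydroxy-3-[(2S)-1-hydroxypropan-2-yl]-7a-methyl-5-methylideneoctahydro-4H-inden-4-one, 3-H/3a-H/7a-CH3/7-OH on one face | O=C1C(=C)C[C@H](O)[C@@]2(C)CC[C@@H]([C@H](C)CO)[C@@H]12 | intermediate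
15 | 5-(1,3-dioxolan-2-ylmethyl)-7-hydroxy-3-[(2S)-1-hydroxypropan-2-yl]-7a-methyloctahydro-4H-inden-4-one, C-5 arm cis to 7-OH | O=C1[C@H](CC2OCCO2)C[C@H](O)[C@@]3(C)CC[C@@H]([C@H](C)CO)[C@@H]13 | intermediate
16 | (2S)-2-[5-(1,3-dioxolan-2-ylmethyl)-7-hydroxy-7a-methyl-4-oxooctahydro-1H-inden-3-yl]propanal | O=C1[C@H](CC2OCCO2)C[C@H](O)[C@@]3(C)CC[C@@H]([C@H](C)C=O)[C@@H]13 | intermediate
17 | 5-(1,3-dioxolan-2-ylmethyl)-7a-methyl-4-oxo-3-[(2S)-1-oxopropan-2-yl]octahydro-1H-inden-7-yl propanoate | O=C1[C@H](CC2OCCO2)C[C@H](OC(=O)CC)[C@@]3(C)CC[C@@H]([C@H](C)C=O)[C@@H]13 | intermediate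
18 | but-2-yn-1-ol | CC#CCO | starting material
19 | but-2-yn-1-yl methyl carbonate | CC#CCOC(=O)OC | intermediate
20 | 2-(buta-2,3-dien-2-yl)-4,4,5,5-tetramethyl-1,3,2-dioxaborolane | C=C=C(C)B1OC(C)(C)C(C)(C)O1 | intermediate
21 | 5-(1,3-dioxolan-2-ylmethyl)-3-[(2S,3S)-3-hydroxyhept-5-yn-2-yl]-7a-methyl-4-oxooctahydro-1H-inden-7-yl propanoate | O=C1[C@H](CC2OCCO2)C[C@H](OC(=O)CC)[C@@]3(C)CC[C@@H]([C@H](C)[C@@H](O)CC#CC)[C@@H]13 | intermediate
22 | 3-[(2S,3S)-3-acetoxyhept-5-yn-2-yl]-5-(1,3-dioxolan-2-ylmethyl)-7a-methyl-4-oxooctahydro-1H-inden-7-yl propanoate | O=C1[C@H](CC2OCCO2)C[C@H](OC(=O)CC)[C@@]3(C)CC[C@@H]([C@H](C)[C@@H](OC(C)=O)CC#CC)[C@@H]13 | intermediate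
23 | 3-[(2S,3S)-3-acetoxyhept-5-yn-2-yl]-5-(1,3-dioxolan-2-ylmethyl)-7a-methyl-4-methylideneoctahydro-1H-inden-7-yl propanoate | C=C1[C@H](CC2OCCO2)C[C@H](OC(=O)CC)[C@@]3(C)CC[C@@H]([C@H](C)[C@@H](OC(C)=O)CC#CC)[C@@H]13 | intermediate
24 | alkenylzirconocene chloride from 23 (Zr on the methyl-bearing alkene carbon, H and Zr cis) | C=C1[C@H](CC2OCCO2)C[C@H](OC(=O)CC)[C@@]3(C)CC[C@@H]([C@H](C)[C@@H](OC(C)=O)C/C=C(/[Zr](Cl)(C4C=CC=C4)C4C=CC=C4)C)[C@@H]13 | intermediate (not isolated)
25 | 3-[(2S,3S,5E)-3-acetoxy-6-iodohept-5-en-2-yl]-5-(1,3-dioxolan-2-ylmethyl)-7a-methyl-4-methylideneoctahydro-1H-inden-7-yl propanoate | C=C1[C@H](CC2OCCO2)C[C@H](OC(=O)CC)[C@@]3(C)CC[C@@H]([C@H](C)[C@@H](OC(C)=O)C/C=C(/I)C)[C@@H]13 | intermediate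
26 | 3-[(2S,3S,5E)-3-acetoxy-6-iodohept-5-en-2-yl]-7a-methyl-4-methylidene-5-(2-oxoethyl)octahydro-1H-inden-7-yl propanoate | C=C1[C@H](CC=O)C[C@H](OC(=O)CC)[C@@]2(C)CC[C@@H]([C@H](C)[C@@H](OC(C)=O)C/C=C(/I)C)[C@@H]12 | intermediate
27 | tricyclic (E)-allylic alcohol (5-6-11 ring system, (R)-carbinol, acetate and propionate in place) | C=C1[C@H]2C[C@H](OC(=O)CC)[C@@]3(C)CC[C@@H]([C@H](C)[C@@H](OC(C)=O)C/C=C(\C)[C@H](O)C2)[C@@H]13 | intermediate
28 | CNP0415604.1 | C=C1[C@H]2C[C@H](OC(=O)CC)[C@@]3(C)CC[C@@H]([C@H](C)[C@@H](OC(C)=O)C[C@@H]4O[C@@]4(C)[C@H](O)C2)[C@@H]13 | target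

Total step count: 20. Longest linear sequence: 18 steps (steps 1–11 and 14–20); steps 12–13 make the allenylboronate.

Steps most likely to fail

Step 19. The alkenylchromium may add to the wrong face of the aldehyde in the medium-ring transition state, and oligomers may compete with ring closure. The fallback sets out from 26 and returns at 27. The same ring closure is run without regard to the carbinol configuration and gives 27 mixed with its carbinol epimer, the (S)-allylic alcohol F1. The mixture is oxidised with MnO2 (CH2Cl2, rt; only the allylic alcohol reacts) to the macrocyclic enone F2. F2 is then reduced with (S)-2-methyl-CBS-oxazaborolidine and catecholborane (toluene, −78 °C), where the reagent rather than the ring chooses the face (alkenyl as the large group), to give 27.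

Step 20. The peracid may attack the other alkene face and give the erythro epoxide if the ring holds the hydroxyl in the alkene plane instead of perpendicular to it on the outer face. The fallback sets out from 27 and returns at 28: reagent-controlled epoxidation with the L-fructose-derived ketone catalyst (enantiomer of the Shi ketone), KHSO5 (Oxone), K2CO3, MeCN–dimethoxymethane–buffer, 0 °C. Its spiro transition state selects the required face of the trisubstituted E-alkene and leaves the 1,1-disubstituted alkene alone. This fallback makes no new compound (F0).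

Step 4. The ruthenium catalyst may discriminate poorly between the faces of the 1,1-disubstituted alkene. The fallback sets out from 5 and returns at 6. MnO2 (CH2Cl2, rt) oxidises 5 to the 2-substituted acrolein F3. An ene-reductase (flavin-dependent, Old Yellow Enzyme class; NADPH recycled with glucose and glucose dehydrogenase, pH 7 buffer, 30 °C) reduces the C=C bond with enzyme-controlled protonation at the α-carbon to the (2S)-aldehyde F4. NaBH(OAc)3 (CH2Cl2, rt) then reduces the aldehyde in the presence of the hindered ketone to 6.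

Further compounds
F1 | step 19 | carbinol epimer of 27, (S)-allylic alcohol | C=C1[C@H]2C[C@H](OC(=O)CC)[C@@]3(C)CC[C@@H]([C@H](C)[C@@H](OC(C)=O)C/C=C(\C)[C@@H](O)C2)[C@@H]13
F2 | step 19 | macrocyclic (E)-enone | C=C1[C@H]2C[C@H](OC(=O)CC)[C@@]3(C)CC[C@@H]([C@H](C)[C@@H](OC(C)=O)C/C=C(\C)C(=O)C2)[C@@H]13
F0 | step 20 | none | none
F3 | step 4 | 2-[(1R,4R)-4-(dimethoxymethyl)-4-methyl-3-oxocyclohexyl]prop-2-enal | COC(OC)[C@@]1(C)CC[C@@H](C(=C)C=O)CC1=O
F4 | step 4 | (2S)-2-[(1R,4R)-4-(dimethoxymethyl)-4-methyl-3-oxocyclohexyl]propanal | COC(OC)[C@@]1(C)CC[C@@H]([C@H](C)C=O)CC1=O
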